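The flask cannot exchange more ligand than the gas has handed over, so I count deliveries before anything else.

starting complex 0.050 M; capture agent 2.50 mM; gas 2.8 mM (held); time 40 s

* how much complex with two exchanged and crystals together there is at 40 s, in percent of the starting complex charged
* the change that raises the amount of complex with two exchanged and crystals together at 40 s, in percent of the starting complex charged most ("none" if none brings more than 2 percentage points) (Monday's / Saturday's / Thursday's / Tuesday's / none)
* amount of complex with two exchanged and crystals together at 40 s, in percent of the starting complex charged, after Saturday's

- Monday's: doubling the saturation concentration of gas, all else as stated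
- Saturday's: doubling the solubility in step 5, all else as stated
- Thursday's: doubling the dissolution coefficient of step 5, all else as stated
- Tuesday's: doubling the transfer coefficient of step 7, all else as stated

- amounts and yields of complex with two exchanged count crystals too
- given per volume of solution although it is solid: crystals
- at the start none of incoming ligand is dissolved
- run time (flask): 40 s

    starting complex + incoming ligand ⇌ leaving ligand + complex with one exchanged (K1 = 620, k1 = 160 /M/s)
    complex with one exchanged + incoming ligand ⇌ leaving ligand + complex with two exchanged (K2 = 180, k2 = 250 /M/s)
    complex with two exchanged + incoming ligand ⇌ leaving ligand + complex with three exchanged (K3 = 8.1, k3 = 220 /M/s)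
    complex with three exchanged + incoming ligand ⇌ leaving ligand + complex with four exchanged (K4 = 6.1, k4 = 67 /M/s)
    crystals ⇌ complex with two exchanged, rate k5*(cs5 - [complex with two exchanged]) while solid is left; crystals form when [complex with two exchanged] > cs5 (cs5 = 22 mM, k5 = 0.70 /s)
    complex with one exchanged + capture agent → trapped intermediate (k6 = 1.1 /M/s)
    gas ⇌ incoming ligand, rate k7*(csat - [incoming ligand]) (k7 = 1.2 /s, csat = 2.8 mM)

1. The first instants. No incoming ligand is dissolved, so the gas crosses at its full rate, 3.36 mM/s. The first exchange, by its forward rate at the charge, consumes dissolved ligand with a half-life of 0.087 s, shorter than the 0.578 s of the crossing. So at the start the crossing is the rate-limiting step.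

2. The count. At full rate for 40 s, the gas hands over 2.69 incoming ligand per starting complex charged. This number, deliveries per starting complex into a solution kept empty, is my delivery ceiling. Two per complex take 29.8 s at that rate, less than the run, so at full rate the deliveries reach two per complex within the run.

3. The middle. Capture of complex with one exchanged has a half-life of 4.2 min, longer than the run, so I treat it as a small loss. Crystals appear once dissolved complex with two exchanged passes 44.0 % of the charge, and crystals take no part in the third exchange.

4. The end. If two leaving ligands stand per complex charged and dissolved ligand is at saturation, the third exchange balances with complex with three exchanged at 0.227 times dissolved complex with two exchanged. I therefore expect complex with two exchanged to lead, though I reach no figure. Monday's and Tuesday's both raise the ceiling to 5.38, but Monday's also doubles that balance to 0.454, so I put Tuesday's first.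

The forecast gives 71 %, Tuesday's, and 62 % after Saturday's. It agrees with my choice, holding that “faster transfer brings uptake closer to the two-ligand optimum”.

The simulation gives 72.3 %, Tuesday's, and 64.3 % after Saturday's. Tuesday's moves the amount by 5.1 percentage points, above the margin, Thursday's by 0.5 points, Monday's by −2 points, and Saturday's by −8.1 points.

In the flask, the first exchange runs ahead: at 4.00 s it has 20 % of its turnover behind it, the second exchange 3.8 %. At 20.0 s, starting complex stands at 28.5 % and crystals at 0 %. At 40.0 s, starting complex is 2.32 %, crystals hold 26.7 %, and leaving ligand counts 1.88 per complex charged, under the ceiling of 2.69. Watch the clock: in this flask, stopped at 35.9 s, the answer stands 5 points from its value at the asked time.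

In the neighbour flask with 0.20 M of starting complex, the ceiling is 0.672, under one per complex, so at least 32.8 % of starting complex must remain there. That neighbour flask ends with 49.5 % of starting complex and gives 12.4 %.

(The numbers were drawn at random within sensible limits.)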